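The route rests on cutting the C2–C8' bond of the central dihydrofuran ring (C2, C3, O7', C7', C8'). With C2=C3 restored, these five atoms form an aryl vinyl ether: a flavone whose C3 carries the 7-oxygen of a protected kaempferol. A sensitised 6π photocyclisation under Sc(OTf)3/pybox control forges C2–C8', closes the furan ring, moves hydrogen from C8' to C3 and sets both stereocentres in one operation. Precursor 14 keeps a single free 5-OH on the reacting flavone as the only strong Lewis acid anchor, and a benzyloxy group at C5' that shields C6'. Bromination–hydrolysis at C3 and deprotection complete the synthesis.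

Key step: step 9

Remark on numbering: monomers carry the usual flavonoid locants (4' = para position of ring B). In the dimers, plain locants belong to the upper unit (rings A, C, B) and primed locants to the chromone atoms of the lower kaempferol unit (rings A', C'), whose aryl ring is called ring B'.

Assumption: the sense of induction of the Sc(OTf)3/pybox complex cannot be predicted safely. (S,S)-tBu-pybox is written, its commercial (R,R) enantiomer is to be used if the (2S,3R) series results, and the enantiomeric purity is to be checked at 18 and raised there by recrystallisation if needed.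

Step 1
Reactants: 1 kaempferol; 2 acetic anhydride
Product: 3 kaempferol 3,5,7,4'-tetraacetate
Conditions: Ac2O, pyridine, rt
Reagents that add atoms: acetic anhydride CC(=O)OC(C)=O
Why: Pyridine-promoted O-acylation (esterification) caps all four hydroxyls, the chelated 5-OH included, and gives acetates whose lability differs by position, which the next steps use.

Step 2
Reactants: 3 kaempferol 3,5,7,4'-tetraacetate; 4 benzyl bromide
Product: 5 3,5-di-O-acetyl-7,4'-di-O-benzylkaempferol
Conditions: BnBr (2.5 equiv), K2CO3, KI (cat.), acetone, reflux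
Reagents that add atoms: benzyl bromide BrCc1ccccc1
Why: Alkylative deacetylation coupled to a Williamson ether synthesis: carbonate cleaves only the two most activated aryl acetates (O7, para to the pyrone carbonyl, and O4' on ring B), the phenoxides are benzylated as they form, and the 3- and 5-acetates stay in place.

Step 3
Reactants: 5 3,5-di-O-acetyl-7,4'-di-O-benzylkaempferol
Product: 6 7,4'-di-O-benzylkaempferol (3-OH and 5-OH free)
Conditions: NH3 (7 M in MeOH), THF, 0 °C to rt, Ar
Reagents that add atoms: none
Why: Aminolysis of the enol acetate and the peri acetate is fast under conditions that leave benzyl ethers untouched, and exclusion of air protects the flavonol.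

Step 4
Reactants: 6 7,4'-di-O-benzylkaempferol; 7 trifluoromethanesulfonic anhydride
Product: 8 7,4'-di-O-benzylkaempferol 3-triflate (5-OH free)
Conditions: Tf2O (1.05 equiv), pyridine, CH2Cl2, −40 °C
Reagents that add atoms: trifluoromethanesulfonic anhydride O=S(=O)(OS(=O)(=O)C(F)(F)F)C(F)(F)F
Why: O-Sulfonylation of the enolic 3-OH with one equivalent of anhydride, the 5-OH being held back by its strong hydrogen bond to C4=O.

Step 5
Reactants: 3 kaempferol 3,5,7,4'-tetraacetate; 9 allyl bromide
Product: 10 3,5,4'-tri-O-acetyl-7-O-allylkaempferol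
Conditions: allyl bromide (1.1 equiv), K2CO3 (1.2 equiv), acetone, reflux
Reagents that add atoms: allyl bromide C=CCBr
Why: The same alkylative deacetylation and Williamson etherification, run with about one equivalent of halide, stops at O7 because its acetate releases the most stabilised phenoxide.

Step 6
Reactants: 10 3,5,4'-tri-O-acetyl-7-O-allylkaempferol; 4 benzyl bromide
Product: 12 7-O-allyl-3,5,4'-tri-O-benzylkaempferol, via 7-O-allylkaempferol 11 (not isolated)
Conditions: K2CO3, MeOH/DMF, rt, Ar; MeOH evaporated; BnBr (4 equiv), DMF, 60 °C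
Reagents that add atoms: benzyl bromide BrCc1ccccc1
Why: Carbonate-mediated methanolysis frees the three remaining hydroxyls and a threefold Williamson benzylation follows in the same flask, warm DMF being needed only for the chelated 5-OH, while the allyl ether is inert far below Claisen temperatures.

Step 7
Reactants: 12 7-O-allyl-3,5,4'-tri-O-benzylkaempferol
Product: 13 3,5,4'-tri-O-benzylkaempferol (7-OH free)
Conditions: Pd(PPh3)4 (5 mol%), morpholine, THF, rt
Reagents that add atoms: none
Why: Tsuji–Trost deallylation: zerovalent palladium ionises the allyl aryl ether to a π-allyl complex that morpholine traps, and benzyl ethers are not affected.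

Step 8
Reactants: 8 7,4'-di-O-benzylkaempferol 3-triflate; 13 3,5,4'-tri-O-benzylkaempferol
Product: 14 3-(3,5,4'-tri-O-benzylkaempferol-7-yloxy)-7,4'-bis(benzyloxy)-5-hydroxyflavone
Conditions: Pd2(dba)3 (2.5 mol%), tBuXPhos (6 mol%), K3PO4 (1.1 equiv), toluene, 85 °C, Ar
Reagents that add atoms: none
Why: Buchwald–Hartwig-type C–O coupling in its known enol triflate plus phenol version (aryl enol ether synthesis): zerovalent palladium inserts into the electron-poor C3–OTf bond, the non-chelating 7-phenoxide replaces triflate and the bulky biaryl phosphine drives reductive elimination; the roles are assigned this way because a flavone 7-triflate is an active triflyl donor towards the more basic flavonolate, which is also a chelating and poor nucleophile, and with barely more than one equivalent of base only the acidic 7-OH of 13 is deprotonated, not the 5-OH of 8.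

Step 9
Reactants: 14 3-(3,5,4'-tri-O-benzylkaempferol-7-yloxy)-7,4'-bis(benzyloxy)-5-hydroxyflavone
Product: 16 (2R,3S)-3-deoxy target penta-O-benzyl ether (C2–C8' bond, C3–H syn to ring B, cis-fused, 5-OH free), via carbonyl ylide 15 (not isolated)
Conditions: Sc(OTf)3 (20 mol%), (S,S)-tBu-pybox (30 mol%), [Ir(ppy)2(dtbbpy)]PF6 (2 mol%), CF3CH2OH (5 equiv), iPrOAc/MeCN 3:1, 450 nm LED, −20 °C, Ar; pH 7 buffer work-up
Reagents that add atoms: none
Why: Proposed new method: triplet energy transfer from excited [Ir(ppy)2(dtbbpy)]PF6 should reach only the flavone unit whose 5-OH/C4=O pair is chelated by the Sc(OTf)3–pybox complex, because chelation lowers its triplet energy while free 14 and the fully benzylated lower chromone stay dark (which also avoids the hydrogen abstraction that 3-benzyloxychromones undergo under UV light), and the triplet closes the six-electron, five-atom array C2=C3–O7'–C7'=C8' in the conrotatory sense, a formally 5-endo-trig closure of the dihydrofuran ring, to carbonyl ylide 15. The closest known reaction types are the 6π photocyclisation of 2-aryloxycyclohex-2-enones to cis-fused dihydrobenzofurans with a quaternary β-carbon, its enantioselective variant with Cu(ClO4)2 and a chiral bisoxazoline, and Sc(OTf)3–pybox/sensitiser catalysis of 2'-hydroxychalcone cycloadditions and acrylanilide 6π closures; flavones bearing a 3-aryloxy group have not been used in it. Conrotation places the C8' hydrogen anti to ring B, so a concerted suprafacial 1,4-shift would end in a severely strained trans ring fusion; the alcohol additive bound to Sc(OTf)3 is therefore meant to relay the proton, C3 being protonated on the face syn to ring B, the only one that keeps C4 and O1 on the same side, before C8' loses its proton and ring A' rearomatises. C2 is set in the C2–C8' bond formation by the ligand, whose tert-butyl groups cover one face of the rigidly chelated enone, and C3 follows from C2 through the obligatory cis fusion. Regioselectivity for C8' over C6' is needed and is secured twice: only attack at C8' leaves the C4a'=C8a' bond of pyrone ring C' in place (the pattern of 2-naphthyl ethers closing at C1), and the 5'-benzyl group, turned away from C4'=O, lies next to C6'. Chemoselectivity against loss of O1 from the ylide or from an enol, which would aromatise the new ring to a benzofuran, rests on low temperature, fast proton delivery and the absence of base.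

Step 10
Reactants: 16 (2R,3S)-3-deoxy target penta-O-benzyl ether; 2 acetic anhydride
Product: 18 (2R,3S)-3-deoxy target hexaacetate, via 3-deoxy hexaol 17 (not isolated)
Conditions: H2 (1 atm), Pd/C (10 wt%), EtOAc/THF, rt; filtered under Ar; Ac2O, pyridine, 0 °C to rt
Reagents that add atoms: acetic anhydride CC(=O)OC(C)=O
Why: Heterogeneous hydrogenolysis removes the five primary benzyl groups much faster than it could attack the shielded quaternary C2–O1 bond, and acetylation in pyridine, a base too weak to enolise C4=O, at once replaces every weak benzylic C–H bond and every activating ether by inert, deactivating acetates, so that C3–H becomes the only weak C–H bond and ionisation at C2 is damped; both stereocentres are untouched.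

Step 11
Reactants: 18 (2R,3S)-3-deoxy target hexaacetate; 19 N-bromosuccinimide; 20 water
Product: 22 (2R,3S)-target hexaacetate (C3–OH free), via C3 bromide 21 (not isolated)
Conditions: NBS (1.1 equiv), visible-light lamp, PhCF3, 40 °C; then Ag2CO3, acetone/H2O 10:1, 0 °C to rt, dark
Reagents that add atoms: water O; N-bromosuccinimide O=C1CCC(=O)N1Br (its bromine stays only in 21)
Why: Wohl–Ziegler bromination followed by silver-assisted hydrolysis: the bromine atom abstracts the captodative C3–H (between C4=O and O7'), as it does in alkoxyacetates and acylglycinates and with the tolerance of aryl acetates known from flavanone acetates, the tertiary α-bromo ether is solvolysed by water, no base or enol is involved, and bromine and then hydroxyl must take the place of hydrogen because the two rings can only be cis-fused, so C2 dictates C3.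

Step 12
Reactants: 22 (2R,3S)-target hexaacetate
Product: 23 target CNP0314633.1, (2R,3S)
Conditions: HCl (0.5 M in MeOH), THF, 0 °C to rt, Ar; aqueous work-up
Reagents that add atoms: none
Why: Acid-catalysed transesterification cleaves the six aryl and enol acetates while the hemiketal stays closed, base (which would open it and allow quinone methide formation at C2) is avoided, and neither centre can invert alone because each one fixes the other through the cis ring fusion.

Compound list
1 | kaempferol | O=c1c(O)c(-c2ccc(O)cc2)oc2cc(O)cc(O)c12 | starting material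
2 | acetic anhydride | CC(=O)OC(C)=O | starting material
3 | kaempferol 3,5,7,4'-tetraacetate | O=c1c(OC(C)=O)c(-c2ccc(OC(C)=O)cc2)oc2cc(OC(C)=O)cc(OC(C)=O)c12 | intermediate
4 | benzyl bromide | BrCc1ccccc1 | starting material
5 | 3,5-di-O-acetyl-7,4'-di-O-benzylkaempferol | O=c1c(OC(C)=O)c(-c2ccc(OCc3ccccc3)cc2)oc2cc(OCc3ccccc3)cc(OC(C)=O)c12 | intermediate
6 | 7,4'-di-O-benzylkaempferol | O=c1c(O)c(-c2ccc(OCc3ccccc3)cc2)oc2cc(OCc3ccccc3)cc(O)c12 | intermediate
7 | trifluoromethanesulfonic anhydride | O=S(=O)(OS(=O)(=O)C(F)(F)F)C(F)(F)F | starting material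
8 | 7,4'-di-O-benzylkaempferol 3-triflate | O=c1c(OS(=O)(=O)C(F)(F)F)c(-c2ccc(OCc3ccccc3)cc2)oc2cc(OCc3ccccc3)cc(O)c12 | intermediate
9 | allyl bromide | C=CCBr | starting material
10 | 3,5,4'-tri-O-acetyl-7-O-allylkaempferol | O=c1c(OC(C)=O)c(-c2ccc(OC(C)=O)cc2)oc2cc(OCC=C)cc(OC(C)=O)c12 | intermediate
11 | 7-O-allylkaempferol (not isolated) | O=c1c(O)c(-c2ccc(O)cc2)oc2cc(OCC=C)cc(O)c12 | intermediate
12 | 7-O-allyl-3,5,4'-tri-O-benzylkaempferol | O=c1c(OCc3ccccc3)c(-c2ccc(OCc3ccccc3)cc2)oc2cc(OCC=C)cc(OCc3ccccc3)c12 | intermediate
13 | 3,5,4'-tri-O-benzylkaempferol (7-OH free) | O=c1c(OCc3ccccc3)c(-c2ccc(OCc3ccccc3)cc2)oc2cc(O)cc(OCc3ccccc3)c12 | intermediate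
14 | 3-(3,5,4'-tri-O-benzylkaempferol-7-yloxy)-7,4'-bis(benzyloxy)-5-hydroxyflavone (photoprecursor) | O=c1c(Oc3cc(OCc6ccccc6)c4c(=O)c(OCc6ccccc6)c(-c5ccc(OCc6ccccc6)cc5)oc4c3)c(-c2ccc(OCc6ccccc6)cc2)oc2cc(OCc6ccccc6)cc(O)c12 | intermediate
15 | carbonyl ylide (C2–C8' bond made, C8'–H anti to ring B, O7' oxonium, C3=C4 enolate; not isolated) | [O-]C1=C2[O+]=C3C=C(OCc4ccccc4)C4=C(OC(c5ccc(OCc6ccccc6)cc5)=C(OCc5ccccc5)C4=O)[C@@H]3[C@@]2(c2ccc(OCc3ccccc3)cc2)Oc2cc(OCc3ccccc3)cc(O)c12 | intermediate
16 | (2R,3S)-3-deoxy target penta-O-benzyl ether, cis-fused, 5-OH free | O=C1c2c(O)cc(OCc6ccccc6)cc2O[C@]2(c3ccc(OCc6ccccc6)cc3)c3c(cc(OCc6ccccc6)c4c(=O)c(OCc6ccccc6)c(-c5ccc(OCc6ccccc6)cc5)oc34)O[C@H]12 | intermediate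
17 | (2R,3S)-3-deoxy target, hexaol (not isolated) | O=C1c2c(O)cc(O)cc2O[C@]2(c3ccc(O)cc3)c3c(cc(O)c4c(=O)c(O)c(-c5ccc(O)cc5)oc34)O[C@H]12 | intermediate
18 | (2R,3S)-3-deoxy target hexaacetate | O=C1c2c(OC(C)=O)cc(OC(C)=O)cc2O[C@]2(c3ccc(OC(C)=O)cc3)c3c(cc(OC(C)=O)c4c(=O)c(OC(C)=O)c(-c5ccc(OC(C)=O)cc5)oc34)O[C@H]12 | intermediate
19 | N-bromosuccinimide | O=C1CCC(=O)N1Br | starting material
20 | water | O | starting material
21 | (2R,3R)-3-bromo hexaacetate (bromine in the place of hydrogen, cis-fused; not isolated) | O=C1c2c(OC(C)=O)cc(OC(C)=O)cc2O[C@]2(c3ccc(OC(C)=O)cc3)c3c(cc(OC(C)=O)c4c(=O)c(OC(C)=O)c(-c5ccc(OC(C)=O)cc5)oc34)O[C@]12Br | intermediate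
22 | (2R,3S)-target hexaacetate (C3–OH free) | O=C1c2c(OC(C)=O)cc(OC(C)=O)cc2O[C@]2(c3ccc(OC(C)=O)cc3)c3c(cc(OC(C)=O)c4c(=O)c(OC(C)=O)c(-c5ccc(OC(C)=O)cc5)oc34)O[C@]12O | intermediate
23 | CNP0314633.1, (2R,3S) | O=C1c2c(O)cc(O)cc2O[C@]2(c3ccc(O)cc3)c3c(cc(O)c4c(=O)c(O)c(-c5ccc(O)cc5)oc34)O[C@]12O | target

Total step count: 12. Longest linear sequence: 9 steps (1, 5, 6, 7, 8, 9, 10, 11, 12). The branch through steps 2, 3 and 4 is equally long.

Steps most likely to fail

**Step 9.**
- **What may go wrong:** the ylide may expel O1 and aromatise, closure at the fully substituted C2 may be too slow, or the catalyst may discriminate the two enone faces poorly.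
- **Start of the fallback:** it uses known chemistry without light and sets out from 6 and 13.
- **Oxidation:** flavonol 6 is oxidised with PhI(OAc)2 in methanol, the established two-electron oxidation of 3-hydroxyflavones. This gives 7-benzyloxy-2-(4-benzyloxyphenyl)-3,5-dihydroxy-2,3-dimethoxychroman-4-one F1.
- **Condensation:** acid-catalysed condensation of F1 with phenol 13 (BF3·OEt2, CH2Cl2, −40 °C) follows the pattern by which ninhydrin and other vicinal polycarbonyl compounds add phenols. Friedel–Crafts attack of C8' on the C2 oxocarbenium ion, with C6' again screened by the 5'-benzyl group, and ketal exchange at C3 by O7' should give the racemic cis-fused 3-hydroxy pentabenzyl ether F2.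
- **Resolution and return:** preparative HPLC on a chiral stationary phase should deliver the (2R,3S)-3-hydroxy pentabenzyl ether F3. Hydrogenolysis (H2, Pd/C, EtOAc/THF) then comes back to the route at 23.

**Step 11.**
- **What may go wrong:** the C3 radical may break the C2–O1 bond, since loss of an aryloxyl radical aromatises the furan ring, faster than it captures bromine. Nuclear bromination may also intrude.
- **Fallback:** it sets out from 18 and inserts oxygen directly into C3–H with methyl(trifluoromethyl)dioxirane (CH2Cl2/1,1,1-trifluoroacetone, −20 °C). This is a concerted hydroxylation with retention that passes through neither a free radical nor an enol. It comes back to the route at 22 and makes no new compound (F0).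

**Step 8.**
- **What may go wrong:** C–O reductive elimination from the hindered vinylpalladium aryloxide may be slower than hydrolytic or reductive loss of the triflate.
- **Fallback:** it reverses the roles and changes the metal, setting out from 13 and 6.
- **Boronate:** phenol 13 is converted with Tf2O and pyridine into 3,5,4'-tri-O-benzylkaempferol 7-triflate F4. Miyaura borylation (B2pin2, PdCl2(dppf), KOAc, dioxane, 80 °C) gives 3,5,4'-tri-O-benzylkaempferol-7-ylboronic acid pinacol ester F5.
- **Coupling and return:** a Chan–Lam–Evans coupling of F5 with the 3-OH of 6 (Cu(OAc)2, pyridine, 4 Å molecular sieves, air, MeCN, rt; the chelated 5-OH does not react) comes back to the route at 14.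

Further compounds
F1 | step 9 | 7-benzyloxy-2-(4-benzyloxyphenyl)-3,5-dihydroxy-2,3-dimethoxychroman-4-one (racemic mixture of diastereomers) | O=C1c2c(O)cc(OCc3ccccc3)cc2OC(OC)(c2ccc(OCc3ccccc3)cc2)C1(O)OC
F2 | step 9 | racemic cis-fused 3-hydroxy pentabenzyl ether (5-OH free) | O=C1c2c(O)cc(OCc6ccccc6)cc2OC2(c3ccc(OCc6ccccc6)cc3)c3c(cc(OCc6ccccc6)c4c(=O)c(OCc6ccccc6)c(-c5ccc(OCc6ccccc6)cc5)oc34)OC12O
F3 | step 9 | (2R,3S)-3-hydroxy pentabenzyl ether (5-OH free) | O=C1c2c(O)cc(OCc6ccccc6)cc2O[C@]2(c3ccc(OCc6ccccc6)cc3)c3c(cc(OCc6ccccc6)c4c(=O)c(OCc6ccccc6)c(-c5ccc(OCc6ccccc6)cc5)oc34)O[C@]12O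
F0 | step 11 | none | none
F4 | step 8 | 3,5,4'-tri-O-benzylkaempferol 7-triflate | O=c1c(OCc3ccccc3)c(-c2ccc(OCc3ccccc3)cc2)oc2cc(OS(=O)(=O)C(F)(F)F)cc(OCc3ccccc3)c12
F5 | step 8 | 3,5,4'-tri-O-benzylkaempferol-7-ylboronic acid pinacol ester | O=c1c(OCc3ccccc3)c(-c2ccc(OCc3ccccc3)cc2)oc2cc(B3OC(C)(C)C(C)(C)O3)cc(OCc3ccccc3)c12
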